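**Retrosynthetic overview**

1. The exocyclic C8=C17 methylene comes from a ring B C7=C8 enal (C17 aldehyde) by reductive 1,3-transposition. The single alkene left by a cycloaddition is therefore moved into place, not hydrogenated.
2. That enal comes from a siloxane-bridged tetracycle. The tetracycle forms in one operation from an open-chain (Z)-enynal hydrosilyl ether: trans-hydrosilylation closes a temporary O19–Si–C6 ring and creates the diene, then an intramolecular Diels–Alder reaction forms C5–C10 and C8–C9.
3. Enabling feature: quaternary C10 carries the C20 formyl group next to C9–H, so C9=C10–CHO is a built-in dienophile and ring B (C5–C10) is its cyclohexene adduct. The C19 oxygen on C4 is syn-diaxial to C20 and 1,3 to C6, so it can be tied to C6 through silicon to fix the diene face.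
4. The enynal comes from a B-alkyl Suzuki union (C1–C10) of two pieces. One is an enyne alcohol whose C4 is set by asymmetric epoxidation and epoxy silyl ether rearrangement. The other is an (E)-2-iodoallylic alcohol that already carries the butenolide, attached by Negishi coupling.
5. Ring order: butenolide (from furanone), then the siloxane ring (temporary), then rings A and B together.

Key step: step 18

Remark: positions follow labdane numbering. C4 bears CH3 (C18) and CH2O (C19), C5/C10 are the ring fusion, C20 is the formyl carbon, C8=C17 is the methylene, C9 bears the C11–C16 side chain. The SMILES is read as the ent-labdane (4R,5R,9R,10R): a trans-decalin with C19 and C20 axial on the same face. Compounds 1, 10, 14 and 17 are taken as commercial.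

**Step 1**
Reactants: 1 pent-1-en-4-yne
Product: 4 (2E)-3-methylhexa-2,5-dien-1-ol, via alkenylalane 2 (not isolated), via lithium alanate 3 (not isolated)
Conditions: AlMe3, Cp2ZrCl2 (cat.), CH2Cl2, 0 °C to rt; n-BuLi, THF, −78 °C; (CH2O)n, rt; aq HCl
Reagents that add atoms: trimethylaluminium C[Al](C)C; formaldehyde (as paraformaldehyde) C=O
Why: Negishi zirconium-catalysed carboalumination adds Me and Al syn across the terminal alkyne only, and hydroxymethylation of the alanate with retention should give the E trisubstituted allylic alcohol.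

**Step 2**
Reactants: 4 (2E)-3-methylhexa-2,5-dien-1-ol
Product: 5 [(2S,3S)-3-methyl-3-(prop-2-en-1-yl)oxiran-2-yl]methanol
Conditions: Ti(OiPr)4 (cat.), L-(+)-diethyl tartrate (cat.), t-BuOOH, 4 Å MS, CH2Cl2, −20 °C
Reagents that add atoms: tert-butyl hydroperoxide CC(C)(C)OO
Why: Sharpless asymmetric epoxidation touches only the allylic alcohol alkene, and with L-(+)-tartrate an E-3,3-disubstituted allylic alcohol should give the (2S,3S)-epoxide, the source of all absolute configuration.

**Step 3**
Reactants: 5 [(2S,3S)-3-methyl-3-(prop-2-en-1-yl)oxiran-2-yl]methanol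
Product: 6 TBS ether of 5
Conditions: TBSCl, imidazole, DMF, rt
Reagents that add atoms: tert-butyldimethylsilyl chloride CC(C)(C)[Si](C)(C)Cl
Why: Standard silylation supplies the siloxymethyl group that has to migrate in the next step.

**Step 4**
Reactants: 6 TBS ether of 5
Product: 7 (2S)-2-{[(tert-butyldimethylsilyl)oxy]methyl}-2-methylpent-4-enal
Conditions: MeAl(OAr)2 (Ar = 4-bromo-2,6-di-tert-butylphenyl, 20 mol %), CH2Cl2, −78 to −40 °C
Reagents that add atoms: none
Why: In this epoxy silyl ether to β-siloxy aldehyde rearrangement (semipinacol type) the bulky aluminium Lewis acid opens the epoxide at the tertiary carbon and the siloxymethyl group migrates anti to the leaving oxygen, so quaternary C4 forms with inversion and full chirality transfer.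

**Step 5**
Reactants: 7 (2S)-2-{[(tert-butyldimethylsilyl)oxy]methyl}-2-methylpent-4-enal
Product: 8 (R)-tert-butyl[(2-ethynyl-2-methylpent-4-en-1-yl)oxy]dimethylsilane
Conditions: dimethyl (1-diazo-2-oxopropyl)phosphonate, K2CO3, MeOH, rt
Reagents that add atoms: Ohira–Bestmann reagent CC(=O)C(=[N+]=[N-])P(=O)(OC)OC
Why: Ohira–Bestmann (Seyferth–Gilbert) homologation converts the non-enolisable aldehyde into the C5≡C6 terminal alkyne without touching C4.

**Step 6**
Reactants: 8 (R)-tert-butyl[(2-ethynyl-2-methylpent-4-en-1-yl)oxy]dimethylsilane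
Product: 9 (2R)-2-ethynyl-2-methylpent-4-en-1-ol
Conditions: TBAF, THF, rt
Reagents that add atoms: none
Why: Fluoride desilylation frees the neopentyl C19 hydroxyl group that later carries the silicon tether, and nothing else in 8 is fluoride-sensitive.

**Step 7**
Reactants: 10 3,3-diethoxyprop-1-yne
Product: 12 (1E)-3,3-diethoxy-1-iodoprop-1-ene, via alkenylzirconocene 11 (not isolated)
Conditions: Cp2Zr(H)Cl, THF, rt; I2, 0 °C
Reagents that add atoms: iodine II
Why: Hydrozirconation adds H and Zr syn with Zr at the terminus, and iodinolysis with retention should give the E vinyl iodide with the acetal intact.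

**Step 8**
Reactants: 9 (2R)-2-ethynyl-2-methylpent-4-en-1-ol; 12 (1E)-3,3-diethoxy-1-iodoprop-1-ene
Product: 13 (2R,5E)-7,7-diethoxy-2-methyl-2-(prop-2-en-1-yl)hept-5-en-3-yn-1-ol
Conditions: PdCl2(PPh3)2 (cat.), CuI (cat.), Et3N, THF, rt
Reagents that add atoms: none
Why: Sonogashira coupling joins C6 and C7 with retention of the E geometry and tolerates the free alcohol, the acetal and the terminal alkene.

**Step 9**
Reactants: 14 furan-2(5H)-one
Product: 16 3-bromofuran-2(5H)-one, via dibromolactone 15 (not isolated)
Conditions: Br2, CH2Cl2, reflux; Et3N, 0 °C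
Reagents that add atoms: bromine BrBr
Why: Bromine addition followed by E1cB loss of HBr (removal of the acidic α-proton, loss of the β-bromide) should leave bromine on the α-carbon.

**Step 10**
Reactants: 17 tert-butyldimethyl(prop-2-yn-1-yloxy)silane
Product: 19 5-[(tert-butyldimethylsilyl)oxy]pent-3-yn-1-ol, via lithium acetylide 18 (not isolated)
Conditions: n-BuLi, THF–DMPU, −78 °C; ethylene oxide, to rt; H2O
Reagents that add atoms: ethylene oxide C1CO1
Why: Acetylide opening of ethylene oxide adds C11 and C12 and gives the two hydroxyl termini already differentiated.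

**Step 11**
Reactants: 19 5-[(tert-butyldimethylsilyl)oxy]pent-3-yn-1-ol
Product: 20 tert-butyl[(5-iodopent-2-yn-1-yl)oxy]dimethylsilane
Conditions: I2, PPh3, imidazole, CH2Cl2, 0 °C
Reagents that add atoms: iodine II
Why: Appel-type iodination converts the unhindered primary alcohol into the iodide under neutral conditions.

**Step 12**
Reactants: 20 tert-butyl[(5-iodopent-2-yn-1-yl)oxy]dimethylsilane; 16 3-bromofuran-2(5H)-one
Product: 22 3-{5-[(tert-butyldimethylsilyl)oxy]pent-3-yn-1-yl}furan-2(5H)-one, via alkylzinc iodide 21 (not isolated)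
Conditions: Zn dust, LiCl, THF, 40 °C; 16, Pd(OAc)2 (cat.), SPhos (cat.), THF, rt
Reagents that add atoms: none
Why: Negishi sp3–sp2 coupling of a primary alkylzinc iodide with an α-bromo enoate-type halide forms C12–C13, and the mild organozinc does not attack the lactone.

**Step 13**
Reactants: 22 3-{5-[(tert-butyldimethylsilyl)oxy]pent-3-yn-1-yl}furan-2(5H)-one
Product: 23 3-(5-hydroxypent-3-yn-1-yl)furan-2(5H)-one
Conditions: AcOH–THF–H2O, rt
Reagents that add atoms: none
Why: Mild acid hydrolysis removes the primary propargylic silyl ether and avoids base at the butenolide.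

**Step 14**
Reactants: 23 3-(5-hydroxypent-3-yn-1-yl)furan-2(5H)-one
Product: 25 3-[(3E)-5-hydroxy-4-iodopent-3-en-1-yl]furan-2(5H)-one, via alkenylstannane 24 (not isolated)
Conditions: Bu3SnH, Mo(CO)3(CNtBu)3 (cat.), hydroquinone (cat.), THF, 55 °C; I2, CH2Cl2, 0 °C
Reagents that add atoms: iodine II
Why: Molybdenum-catalysed hydrostannation adds H and Sn syn with tin on the alkyne carbon next to the carbinol, and iododestannylation with retention leaves iodine trans and CH2OH (C20) cis to C11.

**Step 15**
Reactants: 13 (2R,5E)-7,7-diethoxy-2-methyl-2-(prop-2-en-1-yl)hept-5-en-3-yn-1-ol; 25 3-[(3E)-5-hydroxy-4-iodopent-3-en-1-yl]furan-2(5H)-one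
Product: 27 3-[(3Z,8R,11E)-13,13-diethoxy-4,8-bis(hydroxymethyl)-8-methyltrideca-3,11-dien-9-yn-1-yl]furan-2(5H)-one, via bis-borane adduct 26 (not isolated)
Conditions: 9-BBN (2.2 equiv), THF, 0 °C to rt; 25, PdCl2(dppf) (cat.), AsPh3 (cat.), Cs2CO3, DMF–H2O, rt
Reagents that add atoms: none
Why: In this B-alkyl Suzuki–Miyaura coupling 9-BBN hydroborates the terminal alkene much faster than the internal conjugated enyne (the hydroxyl group only consumes one equivalent), and the coupling replaces iodine with retention, so C20 and C11 stay cis.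

**Step 16**
Reactants: 27 the diol of step 15
Product: 28 3-[(3Z,8R,11E)-13,13-diethoxy-4-formyl-8-(hydroxymethyl)-8-methyltrideca-3,11-dien-9-yn-1-yl]furan-2(5H)-one
Conditions: MnO2, CH2Cl2, 0 °C to rt
Reagents that add atoms: none
Why: MnO2 allylic oxidation takes only the C20 alcohol and leaves the neopentyl C19 alcohol, its neutral heterogeneous conditions should preserve the Z geometry, and 28 can be handled because no diene is present yet.

**Step 17**
Reactants: 28 the hydroxy (Z)-enynal of step 16
Product: 29 dimethylsilyl ether of 28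
Conditions: ClSiHMe2, Et3N, CH2Cl2, 0 °C; filtration through Celite, used at once
Reagents that add atoms: chlorodimethylsilane C[SiH](C)Cl
Why: Simple O-silylation places the Si–H bond on O19, in a homopropargylic relation to C5≡C6.

**Step 18**
Reactants: 29 dimethylsilyl ether of 28
Product: 31 siloxane-bridged tetracyclic adduct (4R,5R,8S,9R,10R), via dienyl siloxane 30 (not isolated)
Conditions: [Cp*Ru(MeCN)3]PF6 (5 mol %), CH2Cl2, 0 °C to rt; then PhMe, BHT, 100 °C
Reagents that add atoms: none
Why: The cationic ruthenium catalyst adds the Si–H bond of 29 trans across C5≡C6 in the 6-endo-dig mode established for hydrosilyl ethers of homopropargylic alcohols (Si to C6, H to C5), which closes the temporary oxasilacyclohexene ring (O19, Si, C6, C5, C4, C19) and thereby switches on the 5E,7E 2-silyl diene of 30. On heating, 30 undergoes a type 1 intramolecular Diels–Alder reaction of the 1,7,9-decatriene class (closest known types: thermal cyclisation of trienals to trans-fused octalins and cycloadditions of cyclic siloxane dienes), in which C5–C10 and C8–C9 form suprafacially on both partners, so ring A closes through the C1–C4 tether and ring B closes as the new cyclohexene in the same event. C5 is controlled by C4, the only stereocentre of 29: the siloxane ring holds C19 close to the diene plane on the C6 side, so C3 and the dienophile it carries can reach only one face of C5, which places C19 axial and the C4 methyl group equatorial on ring A. C9 and C10 are controlled by the Z geometry of the enal (C20 and C11 stay cis) and by the endo position of the formyl group (H5 anti to C20, trans-decalin), an orientation favoured by secondary orbital overlap and enforced sterically because the exo mode would put C9 instead of the flat formyl group 1,3-diaxial to the locked axial C19. C8 (C17 cis to C11) follows from the E C7=C8 bond and is erased in step 20. The step needs alkyne-over-carbonyl selectivity in the hydrosilylation, secured by the intramolecular six-ring delivery and the alkynophilic catalyst, and enal-over-butenolide selectivity in the cycloaddition, secured because only C9=C10 can reach the diene through a six-membered tether.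

**Step 19**
Reactants: 31 siloxane-bridged tetracyclic adduct
Product: 33 C19 acetate C6 silanol 17,20-dialdehyde, via bromosilane bromoether 32 (not isolated)
Conditions: AcBr (2.5 equiv), SnBr2 (5 mol %), CH2Cl2, −20 to 0 °C; aq NaHCO3
Reagents that add atoms: acetyl bromide CC(=O)Br; water O
Why: In this Lewis-acid-catalysed acylative cleavage of a silyl ether the acyl group goes to O19 and bromide to silicon, so C19–OAc forms without ever releasing a free C19 hydroxyl group next to the C20 formyl group (which would close a lactol), while the acetal passes through its α-bromo ether to the C17 aldehyde on aqueous work-up, where any 1-bromoalkyl acetate formed reversibly at C20 also reverts.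

**Step 20**
Reactants: 33 C19 acetate C6 silanol 17,20-dialdehyde
Product: 35 19-acetoxy-ent-labda-7,13-diene-17,20-dial-16,15-olide, via deconjugated dialdehyde 34 (not isolated)
Conditions: TBAF, H2O, THF, 0 °C to rt; DBU (cat.), rt
Reagents that add atoms: none
Why: Fluoride-promoted protodesilylation of the vinylsilanol followed by base-catalysed conjugation through the C8 dienolate (γ-protonation at C6) should move the alkene to C7=C8, erasing C8, while C9 is untouched because it sits on the α-carbon of the enal.

**Step 21**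
Reactants: 35 19-acetoxy-ent-labda-7,13-diene-17,20-dial-16,15-olide
Product: 36 C17 tosylhydrazone of 35
Conditions: TsNHNH2 (1.0 equiv), THF, rt
Reagents that add atoms: p-toluenesulfonyl hydrazide Cc1ccc(cc1)S(=O)(=O)NN
Why: In this hydrazone condensation one equivalent of reagent should pick the exposed C17 enal over the axial neopentyl C20 aldehyde, which is flanked by C1, C9 and the C19 acetoxymethyl group.

**Step 22**
Reactants: 36 C17 tosylhydrazone of 35
Product: 38 target CNP0109410.1, via allylic diazene 37 (not isolated)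
Conditions: catecholborane (1.2 equiv), CHCl3, −40 to 0 °C; NaOAc·3H2O, reflux
Reagents that add atoms: none
Why: In this Kabalka-type tosylhydrazone reduction, 1,2-reduction of C=N, acetate-induced loss of sulfinate and retro-ene loss of N2 from 37 deliver H to C7 and shift the alkene to the exocyclic C8=C17 position, a placement fixed by the mechanism that touches no stereocentre.

**Compound list**

1 | pent-1-en-4-yne | C=CCC#C | starting material
2 | (E)-dimethyl(2-methylpenta-1,4-dien-1-yl)alane | C=CC/C(C)=C/[Al](C)C | intermediate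
3 | lithium butyl(dimethyl)[(E)-2-methylpenta-1,4-dien-1-yl]aluminate | [Li+].C=CC/C(C)=C/[Al-](C)(C)CCCC | intermediate
4 | (2E)-3-methylhexa-2,5-dien-1-ol | C=CC/C(C)=C/CO | intermediate
5 | [(2S,3S)-3-methyl-3-(prop-2-en-1-yl)oxiran-2-yl]methanol | OC[C@@H]1O[C@@]1(C)CC=C | intermediate
6 | tert-butyldimethylsilyl ether of 5 | CC(C)(C)[Si](C)(C)OC[C@@H]1O[C@@]1(C)CC=C | intermediate
7 | (2S)-2-{[(tert-butyldimethylsilyl)oxy]methyl}-2-methylpent-4-enal | O=C[C@](C)(CO[Si](C)(C)C(C)(C)C)CC=C | intermediate
8 | (R)-tert-butyl[(2-ethynyl-2-methylpent-4-en-1-yl)oxy]dimethylsilane | C#C[C@](C)(CO[Si](C)(C)C(C)(C)C)CC=C | intermediate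
9 | (2R)-2-ethynyl-2-methylpent-4-en-1-ol | C#C[C@](C)(CO)CC=C | intermediate
10 | 3,3-diethoxyprop-1-yne | C#CC(OCC)OCC | starting material
11 | chloro[(E)-3,3-diethoxyprop-1-en-1-yl]zirconocene | CCOC(OCC)/C=C/[Zr](Cl)(C1C=CC=C1)C1C=CC=C1 | intermediate
12 | (1E)-3,3-diethoxy-1-iodoprop-1-ene | CCOC(OCC)/C=C/I | intermediate
13 | (2R,5E)-7,7-diethoxy-2-methyl-2-(prop-2-en-1-yl)hept-5-en-3-yn-1-ol | CCOC(OCC)/C=C/C#C[C@](C)(CO)CC=C | intermediate
14 | furan-2(5H)-one | O=C1C=CCO1 | starting material
15 | 3,4-dibromodihydrofuran-2(3H)-one | O=C1OCC(Br)C1Br | intermediate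
16 | 3-bromofuran-2(5H)-one | O=C1OCC=C1Br | intermediate
17 | tert-butyldimethyl(prop-2-yn-1-yloxy)silane | C#CCO[Si](C)(C)C(C)(C)C | starting material
18 | lithium acetylide of 17 | [Li]C#CCO[Si](C)(C)C(C)(C)C | intermediate
19 | 5-[(tert-butyldimethylsilyl)oxy]pent-3-yn-1-ol | OCCC#CCO[Si](C)(C)C(C)(C)C | intermediate
20 | tert-butyl[(5-iodopent-2-yn-1-yl)oxy]dimethylsilane | ICCC#CCO[Si](C)(C)C(C)(C)C | intermediate
21 | {5-[(tert-butyldimethylsilyl)oxy]pent-3-yn-1-yl}zinc iodide | I[Zn]CCC#CCO[Si](C)(C)C(C)(C)C | intermediate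
22 | 3-{5-[(tert-butyldimethylsilyl)oxy]pent-3-yn-1-yl}furan-2(5H)-one | O=C1OCC=C1CCC#CCO[Si](C)(C)C(C)(C)C | intermediate
23 | 3-(5-hydroxypent-3-yn-1-yl)furan-2(5H)-one | O=C1OCC=C1CCC#CCO | intermediate
24 | 3-[(3E)-5-hydroxy-4-(tributylstannyl)pent-3-en-1-yl]furan-2(5H)-one | OC/C([Sn](CCCC)(CCCC)CCCC)=C\CCC1=CCOC1=O | intermediate
25 | 3-[(3E)-5-hydroxy-4-iodopent-3-en-1-yl]furan-2(5H)-one | OC/C(I)=C\CCC1=CCOC1=O | intermediate
26 | bis-9-BBN adduct of 13 (C1 alkylborane, O19 borinate) | CCOC(OCC)/C=C/C#C[C@](C)(COB1C2CCCC1CCC2)CCCB1C2CCCC1CCC2 | intermediate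
27 | 3-[(3Z,8R,11E)-13,13-diethoxy-4,8-bis(hydroxymethyl)-8-methyltrideca-3,11-dien-9-yn-1-yl]furan-2(5H)-one | OC/C(CCC[C@@](C)(CO)C#C/C=C/C(OCC)OCC)=C\CCC1=CCOC1=O | intermediate
28 | 3-[(3Z,8R,11E)-13,13-diethoxy-4-formyl-8-(hydroxymethyl)-8-methyltrideca-3,11-dien-9-yn-1-yl]furan-2(5H)-one | O=C/C(CCC[C@@](C)(CO)C#C/C=C/C(OCC)OCC)=C\CCC1=CCOC1=O | intermediate
29 | O19-dimethylsilyl ether of 28 | O=C/C(CCC[C@@](C)(CO[SiH](C)C)C#C/C=C/C(OCC)OCC)=C\CCC1=CCOC1=O | intermediate
30 | (Z)-enal carrying the (5R)-3-[(1E)-3,3-diethoxyprop-1-enyl]-2,2,5-trimethyl-5,6-dihydro-2H-1,2-oxasilin-5-yl diene unit | O=C/C(CCC[C@@]1(C)CO[Si](C)(C)C(/C=C/C(OCC)OCC)=C1)=C\CCC1=CCOC1=O | intermediate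
31 | tetracyclic adduct: trans-fused ent-labd-6-en-20-al, C17 diethyl acetal, O19–SiMe2–C6 bridge, butenolide side chain; C19, C20, C11 and C17 on one face, H5, H8 and H9 on the other | CCOC(OCC)[C@@H]1C=C3[C@@H]2[C@](C)(CO[Si]3(C)C)CCC[C@@]2(C=O)[C@@H]1CCC1=CCOC1=O | intermediate
32 | C19 acetate with C6 bromodimethylsilyl group and C17 α-bromo ethyl ether | CCOC(Br)[C@@H]1C=C([Si](C)(C)Br)[C@@H]2[C@](C)(COC(C)=O)CCC[C@@]2(C=O)[C@@H]1CCC1=CCOC1=O | intermediate
33 | 19-acetoxy-6-(hydroxydimethylsilyl)-ent-labda-6,13-diene-17,20-dial-16,15-olide | O=C[C@@H]1C=C([Si](C)(C)O)[C@@H]2[C@](C)(COC(C)=O)CCC[C@@]2(C=O)[C@@H]1CCC1=CCOC1=O | intermediate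
34 | 19-acetoxy-ent-labda-6,13-diene-17,20-dial-16,15-olide | O=C[C@@H]1C=C[C@@H]2[C@](C)(COC(C)=O)CCC[C@@]2(C=O)[C@@H]1CCC1=CCOC1=O | intermediate
35 | 19-acetoxy-ent-labda-7,13-diene-17,20-dial-16,15-olide | O=CC1=CC[C@@H]2[C@](C)(COC(C)=O)CCC[C@@]2(C=O)[C@@H]1CCC1=CCOC1=O | intermediate
36 | C17 (E)-p-toluenesulfonylhydrazone of 35 | Cc1ccc(cc1)S(=O)(=O)N/N=C/C1=CC[C@@H]2[C@](C)(COC(C)=O)CCC[C@@]2(C=O)[C@@H]1CCC1=CCOC1=O | intermediate
37 | C17 allylic diazene (C7=C8 alkene) | N=NCC1=CC[C@@H]2[C@](C)(COC(C)=O)CCC[C@@]2(C=O)[C@@H]1CCC1=CCOC1=O | intermediate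
38 | [(1R,4aR,5R,8aR)-4a-formyl-1-methyl-6-methylidene-5-[2-(2-oxo-2,5-dihydrofuran-3-yl)ethyl]decahydronaphthalen-1-yl]methyl acetate | C=C1CC[C@@H]2[C@](C)(COC(C)=O)CCC[C@@]2(C=O)[C@@H]1CCC1=CCOC1=O | target

**Step count and risks**

Total step count: 22. Longest linear sequence: 15 (steps 1–6, 8, 15–22).

Steps most likely to fail:

1. **Step 18.** The Z enal may drift to the E isomer (amine traces, metal hydride species, thermal 1,5-hydrogen shift). The enal may also tie up the ruthenium catalyst before the diene exists. The cycloaddition itself may lag because two congested carbons are joined.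
   Fallback: build the diene first and unveil the dienophile last. It sets out from 27. Both hydroxyl groups are silylated (ClSiHMe2, Et3N) to the bis(dimethylsilyl) ether F1. The same ruthenium catalyst cyclises only the homopropargylic Si–H to the siloxane diene silyl ether F2. Brief methanolysis at rt removes only the acyclic allylic silyl ether and gives the dienyl siloxane allylic alcohol F3. MnO2 oxidation then gives 30, where the route is rejoined. The enal is thus formed next to a waiting diene and cyclises to 31 as in step 18.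

2. **Step 19.** The acyl bromide or adventitious HBr may attack the vinylsilane or the formyl group, or the Si–O acylation may stay incomplete.
   Fallback: accept the lactol and open it as a hydrazone. It sets out from 31. TBAF/H2O removes silicon from both O19 and C6, and the hydroxy aldehyde closes to the 19,20-lactol acetal F4. 1,1-Dimethylhydrazine opens it to the C20 dimethylhydrazone alcohol F5. Ac2O/pyridine gives the C19 acetate hydrazone F6. Aqueous oxalic acid in THF hydrolyses the hydrazone and the acetal together to 34, where the route is rejoined for the DBU conjugation of step 20.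

3. **Step 22.** Chemoselectivity may be lost if hydride is delivered to the C20 formyl group in competition with the C=N bond.
   Fallback: reduce both and re-oxidise. It sets out from 36. Excess catecholborane followed by NaOAc·3H2O gives the transposed 20-alcohol F7, with C19 already acetylated. Dess–Martin periodinane oxidises its only free hydroxyl group to 38.

**Further compounds**

F1 | step 18 | bis(dimethylsilyl) ether of 27 | C[SiH](C)OC/C(CCC[C@@](C)(CO[SiH](C)C)C#C/C=C/C(OCC)OCC)=C\CCC1=CCOC1=O
F2 | step 18 | siloxane diene with O20 dimethylsilyl ether | C[SiH](C)OC/C(CCC[C@@]1(C)CO[Si](C)(C)C(/C=C/C(OCC)OCC)=C1)=C\CCC1=CCOC1=O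
F3 | step 18 | dienyl siloxane (Z)-allylic alcohol | OC/C(CCC[C@@]1(C)CO[Si](C)(C)C(/C=C/C(OCC)OCC)=C1)=C\CCC1=CCOC1=O
F4 | step 19 | 19,20-lactol of the desilylated adduct, C17 diethyl acetal | CCOC(OCC)[C@@H]1C=C[C@@H]2[C@]3(C)COC(O)[C@]2(CCC3)[C@@H]1CCC1=CCOC1=O
F5 | step 19 | C20 N,N-dimethylhydrazone with free C19 alcohol | CCOC(OCC)[C@@H]1C=C[C@@H]2[C@](C)(CO)CCC[C@@]2(C=NN(C)C)[C@@H]1CCC1=CCOC1=O
F6 | step 19 | C19 acetate of F5 | CCOC(OCC)[C@@H]1C=C[C@@H]2[C@](C)(COC(C)=O)CCC[C@@]2(C=NN(C)C)[C@@H]1CCC1=CCOC1=O
F7 | step 22 | 20-alcohol corresponding to the target | C=C1CC[C@@H]2[C@](C)(COC(C)=O)CCC[C@@]2(CO)[C@@H]1CCC1=CCOC1=O
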